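**Retrosynthetic overview**

- The strategy rests on ring A, the terminal orsellinic acid unit (C1 CO2H, C2 OH, C4 depside oxygen, C6 CH3). Its two phenolic oxygens are told apart by building the ring from a vinylketene and a silyl ynol ether, so that O2 is born as a silyl ether and O4 as the free phenol.
- Disconnections: the ester between rings B and A (ring B carbonyl to O4 of ring A), the ester between rings C and B, and ring A itself into a diazo keto ester (C1, C4, C5, C6, the methyl and the carboxyl) and (triisopropylsilyloxy)ethyne (C2, C3).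
- Ring order: rings C and B are bought as arenes (3,4,5-trimethoxytoluene, orsellinic acid) and joined into a C–B didepside acid. Ring A is the only ring formed (step 5). Union, desilylation and hydrogenolysis follow.
- Precursor supply: the diazo keto ester comes from a diazoacetate aldol addition and oxidation, which avoids a polymerisable isopropenyl beta-keto ester. The ynol ether comes from trimethylsilylacetylene by acetylide oxidation, O-silylation and C-desilylation.

Key step: step 5

Remark: the target has no stereocentre and no stereogenic double bond. Compounds 3 and 11 are racemic, and their stereocentres disappear in the next event.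

**Route**

Step 1
Reactants: 1 benzyl diazoacetate; 2 methacrolein
Product: 3 benzyl 2-diazo-3-hydroxy-4-methylpent-4-enoate (racemic)
Conditions: DBU (10 mol%), MeCN, 0 °C to rt
Reagents that add atoms: none
Why: DBU-catalysed aldol-type addition of the acidic diazoacetate C–H to the aldehyde carbonyl of the enal (1,2-addition) should give the racemic alpha-diazo-beta-hydroxy ester, whose carbinol stereocentre is erased in step 2.

Step 2
Reactants: 3 benzyl 2-diazo-3-hydroxy-4-methylpent-4-enoate
Product: 4 benzyl 2-diazo-4-methyl-3-oxopent-4-enoate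
Conditions: IBX, DMSO, rt
Reagents that add atoms: none
Why: IBX oxidation of the secondary allylic alcohol under neutral conditions should leave the acid-sensitive diazo group and the 1,1-disubstituted alkene untouched (known oxidation of alpha-diazo-beta-hydroxy esters to diazo keto esters).

Step 3
Reactants: 5 trimethylsilylacetylene
Product: 8 (triisopropylsilyloxy)(trimethylsilyl)ethyne, via lithium acetylide 6 (not isolated), via lithium ynolate 7 (not isolated)
Conditions: n-BuLi, THF, −78 °C; then LiOOt-Bu [from t-BuOOH, LiN(SiMe3)2, THF, −78 °C], −78 to 0 °C; then TIPSOTf, −78 to 0 °C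
Reagents that add atoms: tert-butyl hydroperoxide, CC(C)(C)OO; triisopropylsilyl trifluoromethanesulfonate, CC(C)[Si](OS(=O)(=O)C(F)(F)F)(C(C)C)C(C)C
Why: The lithium acetylide attacks the electrophilic peroxide oxygen of LiOOt-Bu (oxenoid oxidation of an acetylide to an ynolate), and the bulky, hard electrophile TIPSOTf should silylate the ynolate at oxygen rather than at carbon, as it does with other ynolates.

Step 4
Reactants: 8 (triisopropylsilyloxy)(trimethylsilyl)ethyne
Product: 9 (triisopropylsilyloxy)ethyne
Conditions: K2CO3 (cat.), MeOH/THF, 0 °C; short-path distillation, used at once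
Reagents that add atoms: none
Why: Methoxide attacks the unhindered carbon-bound SiMe3 group (protodesilylation of an alkynylsilane), while the hindered O–Si(i-Pr)3 bond and the electron-rich triple bond should survive brief exposure at 0 °C.

Step 5
Reactants: 4 benzyl 2-diazo-4-methyl-3-oxopent-4-enoate; 9 (triisopropylsilyloxy)ethyne
Product: 14 benzyl 4-hydroxy-6-methyl-2-(triisopropylsilyloxy)benzoate, via vinylketene 10 (not isolated), via cyclobutenone 11 (not isolated), via dienylketene 12 (not isolated), via cyclohexadienone 13 (not isolated)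
Conditions: 9 (1.5 equiv), hν (Hg lamp, Vycor filter), degassed ClCH2CH2Cl (0.05 M), rt; then 80 °C
Reagents that add atoms: none
Why: Irradiation expels N2 from 4 and the isopropenyl group shifts to the diazo carbon (photochemical Wolff rearrangement, forming C1–C6) to give vinylketene 10, which adds 9 in a [2+2] cycloaddition in which the alkyne CH bonds to the ketene carbonyl carbon (C3–C4) and the alkyne C–O carbon to the ketene alpha-carbon (C1–C2), giving cyclobutenone 11. Four-electron electrocyclic opening of 11 gives dienylketene 12, and ring A then closes by a thermal six-electron electrocyclisation between the ketene carbon and the terminal CH2 (C4–C5) to cyclohexadienone 13, which tautomerises to phenol 14. This is the diazo ketone variant of the Danheiser benzannulation with a siloxyalkyne, here run on a diazo keto ester. The ketene carbonyl becomes the free C4–OH and the ynol oxygen stays as the C2 silyl ether, so the two resorcinol oxygens are differentiated as the ring forms; no stereocentre is created. The step needs migration of the isopropenyl group and not of the benzyloxy group (the ketone substituent of a diazo keto ester migrates in preference to alkoxy), and the stated [2+2] regiochemistry, which the polarisation of the ynol ether secures because its unsubstituted carbon is the nucleophile. It also needs [2+2] addition across the ketene C=C in preference to hetero-[4+2] addition across the ester carbonyl, which the low heterodiene reactivity of an alkoxycarbonyl ketene favours; excess 9 at high dilution limits acylation of 14 by 10.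

Step 6
Reactants: 15 3,4,5-trimethoxytoluene
Product: 17 2,3,4-trimethoxy-6-methylbenzaldehyde, via iminium salt 16 (not isolated)
Conditions: POCl3, DMF, 0 to 80 °C; then aq NaOAc
Reagents that add atoms: N,N-dimethylformamide, CN(C)C=O; water, O
Why: Vilsmeier–Haack formylation of the electron-rich arene at C2, which is equivalent to C6 and the only kind of free position, should give the aldehyde after hydrolysis of the iminium salt.

Step 7
Reactants: 17 2,3,4-trimethoxy-6-methylbenzaldehyde
Product: 18 2,3,4-trimethoxy-6-methylbenzoic acid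
Conditions: NaClO2, NaH2PO4, 2-methyl-2-butene, t-BuOH/H2O, rt
Reagents that add atoms: sodium chlorite, [Na+].[O-]Cl=O
Why: Pinnick oxidation converts the hindered aryl aldehyde into the acid, and 2-methyl-2-butene traps HOCl so that the electron-rich ring is not chlorinated.

Step 8
Reactants: 19 orsellinic acid
Product: 20 allyl 2,4-dihydroxy-6-methylbenzoate
Conditions: allyl bromide, KHCO3, DMF, rt
Reagents that add atoms: allyl bromide, C=CCBr
Why: The weak base KHCO3 forms only the carboxylate, so SN2 alkylation by allyl bromide gives the ester and leaves both phenols free, and room temperature avoids decarboxylation of the beta-resorcylic acid.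

Step 9
Reactants: 18 2,3,4-trimethoxy-6-methylbenzoic acid; 20 allyl 2,4-dihydroxy-6-methylbenzoate
Product: 22 allyl 2-hydroxy-6-methyl-4-[(2,3,4-trimethoxy-6-methylbenzoyl)oxy]benzoate, via acid chloride 21 (not isolated)
Conditions: 18, (COCl)2, DMF (cat.), CH2Cl2, 0 °C to rt; concentrate; then 20 (1.0 equiv), Et3N, DMAP (cat.), CH2Cl2, 0 °C
Reagents that add atoms: oxalyl chloride, O=C(Cl)C(=O)Cl (supplies only the chlorine of 21)
Why: The acid chloride of the hindered ring C acid acylates (DMAP-catalysed esterification) the more acidic, non-chelated 4-OH of ring B, whereas the 2-OH is hydrogen-bonded to the neighbouring ester carbonyl and shielded by it.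

Step 10
Reactants: 22 allyl 2-hydroxy-6-methyl-4-[(2,3,4-trimethoxy-6-methylbenzoyl)oxy]benzoate
Product: 23 allyl 2-(benzyloxy)-6-methyl-4-[(2,3,4-trimethoxy-6-methylbenzoyl)oxy]benzoate
Conditions: BnBr, K2CO3, DMF, rt
Reagents that add atoms: benzyl bromide, BrCc1ccccc1
Why: Williamson etherification of the remaining chelated 2-OH should proceed cleanly because the doubly ortho-substituted aryl ester of ring C is too hindered to be attacked by phenoxide or carbonate under anhydrous conditions.

Step 11
Reactants: 23 allyl 2-(benzyloxy)-6-methyl-4-[(2,3,4-trimethoxy-6-methylbenzoyl)oxy]benzoate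
Product: 24 2-(benzyloxy)-6-methyl-4-[(2,3,4-trimethoxy-6-methylbenzoyl)oxy]benzoic acid
Conditions: Pd(PPh3)4 (5 mol%), N-methylaniline, THF, rt
Reagents that add atoms: none
Why: Tsuji–Trost deallylation, in which zerovalent palladium ionises the allyl ester and the weakly nucleophilic N-methylaniline traps the pi-allyl fragment, leaves the aryl ester, benzyl ether and methyl ethers untouched.

Step 12
Reactants: 24 2-(benzyloxy)-6-methyl-4-[(2,3,4-trimethoxy-6-methylbenzoyl)oxy]benzoic acid; 14 benzyl 4-hydroxy-6-methyl-2-(triisopropylsilyloxy)benzoate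
Product: 26 benzyl 4-{[2-(benzyloxy)-6-methyl-4-[(2,3,4-trimethoxy-6-methylbenzoyl)oxy]benzoyl]oxy}-6-methyl-2-(triisopropylsilyloxy)benzoate, via acid chloride 25 (not isolated)
Conditions: 24, (COCl)2, DMF (cat.), CH2Cl2, 0 °C to rt; concentrate; then 14, Et3N, DMAP (cat.), CH2Cl2, 0 °C to rt
Reagents that add atoms: oxalyl chloride, O=C(Cl)C(=O)Cl (supplies only the chlorine of 25)
Why: The 2,6-disubstituted ring B acid is activated as its acid chloride and esterifies, under DMAP catalysis, the only free hydroxyl of 14 (O4 of ring A), while the aryl silyl ether and the benzyl ester tolerate the mild base.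

Step 13
Reactants: 26 the silylated tridepside benzyl ester
Product: 27 benzyl 4-{[2-(benzyloxy)-6-methyl-4-[(2,3,4-trimethoxy-6-methylbenzoyl)oxy]benzoyl]oxy}-2-hydroxy-6-methylbenzoate
Conditions: Bu4NF, AcOH, THF, 0 °C
Reagents that add atoms: none
Why: Fluoride cleaves the aryl O–Si bond, and the acetic acid buffer keeps the liberated phenoxide protonated so that the two depside esters are not transesterified.

Step 14
Reactants: 27 the benzyl-protected tridepside
Product: 28 2-hydroxy-4-{[2-hydroxy-6-methyl-4-[(2,3,4-trimethoxy-6-methylbenzoyl)oxy]benzoyl]oxy}-6-methylbenzoic acid (CNP0332884.0)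
Conditions: H2 (1 atm), Pd/C (10% Pd on carbon), EtOAc, rt
Reagents that add atoms: none
Why: Hydrogenolysis over Pd/C removes the benzyl ester of ring A and the benzyl ether of ring B in one operation, while the aryl esters, methyl ethers and arenes are inert, so the target should be obtained after filtration.

**Compound list**

1 | benzyl diazoacetate | [N-]=[N+]=CC(=O)OCc1ccccc1 | starting material
2 | methacrolein | C=C(C)C=O | starting material
3 | benzyl 2-diazo-3-hydroxy-4-methylpent-4-enoate (racemic) | C=C(C)C(O)C(=[N+]=[N-])C(=O)OCc1ccccc1 | intermediate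
4 | benzyl 2-diazo-4-methyl-3-oxopent-4-enoate | C=C(C)C(=O)C(=[N+]=[N-])C(=O)OCc1ccccc1 | intermediate
5 | trimethylsilylacetylene | C#C[Si](C)(C)C | starting material
6 | lithium (trimethylsilyl)acetylide | [Li+].[C-]#C[Si](C)(C)C | intermediate
7 | lithium 2-(trimethylsilyl)ethynolate | [Li+].[O-]C#C[Si](C)(C)C | intermediate
8 | (triisopropylsilyloxy)(trimethylsilyl)ethyne | C[Si](C)(C)C#CO[Si](C(C)C)(C(C)C)C(C)C | intermediate
9 | (triisopropylsilyloxy)ethyne | C#CO[Si](C(C)C)(C(C)C)C(C)C | intermediate
10 | benzyl 3-methyl-2-(oxomethylidene)but-3-enoate (vinylketene) | C=C(C)C(=C=O)C(=O)OCc1ccccc1 | intermediate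
11 | benzyl 1-isopropenyl-4-oxo-2-(triisopropylsilyloxy)cyclobut-2-ene-1-carboxylate (racemic) | C=C(C)C1(C(=O)OCc2ccccc2)C(=O)C=C1O[Si](C(C)C)(C(C)C)C(C)C | intermediate
12 | benzyl (2Z)-2-isopropenyl-5-oxo-3-(triisopropylsilyloxy)penta-2,4-dienoate (dienylketene) | O=C=C/C(O[Si](C(C)C)(C(C)C)C(C)C)=C(\C(C)=C)C(=O)OCc1ccccc1 | intermediate
13 | benzyl 2-methyl-4-oxo-6-(triisopropylsilyloxy)cyclohexa-1,5-diene-1-carboxylate | O=C1C=C(O[Si](C(C)C)(C(C)C)C(C)C)C(C(=O)OCc2ccccc2)=C(C)C1 | intermediate
14 | benzyl 4-hydroxy-6-methyl-2-(triisopropylsilyloxy)benzoate | Cc1cc(O)cc(O[Si](C(C)C)(C(C)C)C(C)C)c1C(=O)OCc1ccccc1 | intermediate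
15 | 3,4,5-trimethoxytoluene | COc1cc(C)cc(OC)c1OC | starting material
16 | N,N-dimethyl-(2,3,4-trimethoxy-6-methylbenzylidene)iminium dichlorophosphate | COc1cc(C)c(C=[N+](C)C)c(OC)c1OC.[O-]P(=O)(Cl)Cl | intermediate
17 | 2,3,4-trimethoxy-6-methylbenzaldehyde | COc1cc(C)c(C=O)c(OC)c1OC | intermediate
18 | 2,3,4-trimethoxy-6-methylbenzoic acid | COc1cc(C)c(C(=O)O)c(OC)c1OC | intermediate
19 | orsellinic acid (2,4-dihydroxy-6-methylbenzoic acid) | Cc1cc(O)cc(O)c1C(=O)O | starting material
20 | allyl 2,4-dihydroxy-6-methylbenzoate | Cc1cc(O)cc(O)c1C(=O)OCC=C | intermediate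
21 | 2,3,4-trimethoxy-6-methylbenzoyl chloride | COc1cc(C)c(C(=O)Cl)c(OC)c1OC | intermediate
22 | allyl 2-hydroxy-6-methyl-4-[(2,3,4-trimethoxy-6-methylbenzoyl)oxy]benzoate | COc1cc(C)c(C(=O)Oc2cc(C)c(C(=O)OCC=C)c(O)c2)c(OC)c1OC | intermediate
23 | allyl 2-(benzyloxy)-6-methyl-4-[(2,3,4-trimethoxy-6-methylbenzoyl)oxy]benzoate | COc1cc(C)c(C(=O)Oc2cc(C)c(C(=O)OCC=C)c(OCc3ccccc3)c2)c(OC)c1OC | intermediate
24 | 2-(benzyloxy)-6-methyl-4-[(2,3,4-trimethoxy-6-methylbenzoyl)oxy]benzoic acid | COc1cc(C)c(C(=O)Oc2cc(C)c(C(=O)O)c(OCc3ccccc3)c2)c(OC)c1OC | intermediate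
25 | 2-(benzyloxy)-6-methyl-4-[(2,3,4-trimethoxy-6-methylbenzoyl)oxy]benzoyl chloride | COc1cc(C)c(C(=O)Oc2cc(C)c(C(=O)Cl)c(OCc3ccccc3)c2)c(OC)c1OC | intermediate
26 | benzyl 4-{[2-(benzyloxy)-6-methyl-4-[(2,3,4-trimethoxy-6-methylbenzoyl)oxy]benzoyl]oxy}-6-methyl-2-(triisopropylsilyloxy)benzoate | COc1cc(C)c(C(=O)Oc2cc(C)c(C(=O)Oc3cc(C)c(C(=O)OCc4ccccc4)c(O[Si](C(C)C)(C(C)C)C(C)C)c3)c(OCc3ccccc3)c2)c(OC)c1OC | intermediate
27 | benzyl 4-{[2-(benzyloxy)-6-methyl-4-[(2,3,4-trimethoxy-6-methylbenzoyl)oxy]benzoyl]oxy}-2-hydroxy-6-methylbenzoate | COc1cc(C)c(C(=O)Oc2cc(C)c(C(=O)Oc3cc(C)c(C(=O)OCc4ccccc4)c(O)c3)c(OCc3ccccc3)c2)c(OC)c1OC | intermediate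
28 | 2-hydroxy-4-{[2-hydroxy-6-methyl-4-[(2,3,4-trimethoxy-6-methylbenzoyl)oxy]benzoyl]oxy}-6-methylbenzoic acid (CNP0332884.0) | COc1cc(C)c(C(=O)Oc2cc(C)c(C(=O)Oc3cc(C)c(C(=O)O)c(O)c3)c(O)c2)c(OC)c1OC | target

**Step count**

Total: 14 steps. Longest linear sequence: 8 steps (15 to 28 through steps 6, 7, 9, 10, 11, 12, 13 and 14).

**Steps most likely to fail**

Step 5. The photochemical stage may go astray: the carbene may react before the Wolff shift, the benzyloxy group may migrate instead of the isopropenyl group, the ketene may be captured across its ester carbonyl in a hetero-[4+2] addition, or the phenol formed may be acylated by remaining ketene. The fallback gives up the construction of ring A and relies on the inherent difference between the two hydroxyls of an orsellinate. It sets out from orsellinic acid 19, which with BnBr and KHCO3 in DMF at rt should give benzyl 2,4-dihydroxy-6-methylbenzoate F1. Acylation of F1 with acid chloride 25 (Et3N, catalytic DMAP, CH2Cl2, 0 °C) should take place at the non-chelated 4-OH, as in step 9. This comes back to the route at 27, one hydrogenolysis from the target.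

Step 3. Oxygen transfer from LiOOt-Bu to the silyl-substituted acetylide may be incomplete, or TIPSOTf may silylate ynolate 7 at carbon to give a bis-silyl ketene. The fallback makes an ynol ether without any ynolate and sets out from diazo keto ester 4. KOt-Bu and trichloroethylene in THF should give (E)-tert-butyl 1,2-dichlorovinyl ether F2, and n-BuLi (2.2 equiv, THF, −78 °C) followed by a methanol quench should give tert-butoxyethyne F3. Irradiation of 4 with F3 under the conditions of step 5, with only gentle warming at 40 °C afterwards, should lead through vinylketene 10 to benzyl 2-tert-butoxy-1-isopropenyl-4-oxocyclobut-2-ene-1-carboxylate F4, then benzyl (2Z)-3-tert-butoxy-2-isopropenyl-5-oxopenta-2,4-dienoate F5, then benzyl 6-tert-butoxy-2-methyl-4-oxocyclohexa-1,5-diene-1-carboxylate F6, and finally benzyl 2-tert-butoxy-4-hydroxy-6-methylbenzoate F7. Acylation of F7 with acid chloride 25 as in step 12 should give benzyl 4-{[2-(benzyloxy)-6-methyl-4-[(2,3,4-trimethoxy-6-methylbenzoyl)oxy]benzoyl]oxy}-2-tert-butoxy-6-methylbenzoate F8. Cleavage of the aryl tert-butyl ether with CF3CO2H in CH2Cl2 at 0 °C comes back to the route at 27.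

Step 4. During C-desilylation the O-silyl group may be lost, methanol may add across the electron-rich triple bond, and the volatile product may be lost on isolation. The fallback keeps the carbon-bound silyl group through the annulation and removes it from the arene. It sets out from 8, which is irradiated with 4 under the conditions of step 5; the siloxy group still directs the [2+2] addition. This should lead through vinylketene 10 to benzyl 1-isopropenyl-4-oxo-2-(triisopropylsilyloxy)-3-(trimethylsilyl)cyclobut-2-ene-1-carboxylate F9, then benzyl (2Z)-2-isopropenyl-5-oxo-3-(triisopropylsilyloxy)-4-(trimethylsilyl)penta-2,4-dienoate F10, then benzyl 2-methyl-4-oxo-6-(triisopropylsilyloxy)-5-(trimethylsilyl)cyclohexa-1,5-diene-1-carboxylate F11, and finally benzyl 4-hydroxy-6-methyl-2-(triisopropylsilyloxy)-3-(trimethylsilyl)benzoate F12. Ipso-protodesilylation of the aryl–SiMe3 bond, which lies between two oxygen substituents (CF3CO2H, CH2Cl2, 0 °C), comes back to the route at 14.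

**Further compounds**

F1 | step 5 | benzyl 2,4-dihydroxy-6-methylbenzoate | Cc1cc(O)cc(O)c1C(=O)OCc1ccccc1
F2 | step 3 | (E)-tert-butyl 1,2-dichlorovinyl ether | Cl/C=C(/Cl)OC(C)(C)C
F3 | step 3 | tert-butoxyethyne | C#COC(C)(C)C
F4 | step 3 | benzyl 2-tert-butoxy-1-isopropenyl-4-oxocyclobut-2-ene-1-carboxylate (racemic) | C=C(C)C1(C(=O)OCc2ccccc2)C(=O)C=C1OC(C)(C)C
F5 | step 3 | benzyl (2Z)-3-tert-butoxy-2-isopropenyl-5-oxopenta-2,4-dienoate | O=C=C/C(OC(C)(C)C)=C(\C(C)=C)C(=O)OCc1ccccc1
F6 | step 3 | benzyl 6-tert-butoxy-2-methyl-4-oxocyclohexa-1,5-diene-1-carboxylate | O=C1C=C(OC(C)(C)C)C(C(=O)OCc2ccccc2)=C(C)C1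
F7 | step 3 | benzyl 2-tert-butoxy-4-hydroxy-6-methylbenzoate | Cc1cc(O)cc(OC(C)(C)C)c1C(=O)OCc1ccccc1
F8 | step 3 | benzyl 4-{[2-(benzyloxy)-6-methyl-4-[(2,3,4-trimethoxy-6-methylbenzoyl)oxy]benzoyl]oxy}-2-tert-butoxy-6-methylbenzoate | COc1cc(C)c(C(=O)Oc2cc(C)c(C(=O)Oc3cc(C)c(C(=O)OCc4ccccc4)c(OC(C)(C)C)c3)c(OCc3ccccc3)c2)c(OC)c1OC
F9 | step 4 | benzyl 1-isopropenyl-4-oxo-2-(triisopropylsilyloxy)-3-(trimethylsilyl)cyclobut-2-ene-1-carboxylate (racemic) | C=C(C)C1(C(=O)OCc2ccccc2)C(=O)C([Si](C)(C)C)=C1O[Si](C(C)C)(C(C)C)C(C)C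
F10 | step 4 | benzyl (2Z)-2-isopropenyl-5-oxo-3-(triisopropylsilyloxy)-4-(trimethylsilyl)penta-2,4-dienoate | O=C=C([Si](C)(C)C)/C(O[Si](C(C)C)(C(C)C)C(C)C)=C(\C(C)=C)C(=O)OCc1ccccc1
F11 | step 4 | benzyl 2-methyl-4-oxo-6-(triisopropylsilyloxy)-5-(trimethylsilyl)cyclohexa-1,5-diene-1-carboxylate | O=C1C([Si](C)(C)C)=C(O[Si](C(C)C)(C(C)C)C(C)C)C(C(=O)OCc2ccccc2)=C(C)C1
F12 | step 4 | benzyl 4-hydroxy-6-methyl-2-(triisopropylsilyloxy)-3-(trimethylsilyl)benzoate | Cc1cc(O)c([Si](C)(C)C)c(O[Si](C(C)C)(C(C)C)C(C)C)c1C(=O)OCc1ccccc1
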